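**Strategy.** The cyclobutane is divided into two two-carbon halves: the pair of ring carbons that carry the 2-aminoimidazoles and the pair that carry the CH2NH-acyl arms. One triplet [2+2] photocycloaddition joins them: maleic anhydride adds to a C2-symmetric (E)-alkene made from D-mannitol, in which each future imidazole C4–C5 unit is still a dioxolane. The route exploits the C2 axis of the all-trans ring and the fact that imidazole C4 is sp2: the two carbinol carbons are stereocentres that steer the face of addition, fix the absolute configuration of the ring, and vanish when the heterocycles are built. Ester equilibration then corrects the anhydride-derived centres to all-trans.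

Key step: step 2

Assumption: the 2-amino-1H-imidazol-4-yl and -5-yl forms are tautomers of one compound, and the target is isolated as the free base.

Remark: the dioxolane carbons are R in 1 and S from 2 onwards; this is a change of CIP priority only, not of spatial arrangement.

Remark: steps 6 and 11 are twofold reactions that each consume two equivalents of a numbered compound (10 and 17); the second equivalent is listed under the reagents that add atoms.

**Step 1**
Reactants: 1 1,2:5,6-di-O-isopropylidene-D-mannitol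
Product: 2 (4S,4'S)-4,4'-[(E)-ethene-1,2-diyl]bis(2,2-dimethyl-1,3-dioxolane)
Conditions: PPh3, imidazole, I2, PhMe, 110 °C
Reagents that add atoms: none
Why: Garegg–Samuelsson deoxygenative olefination of a vicinal diol, in which iodide displaces one oxyphosphonium with inversion and anti-elimination follows, so the threo (C2-symmetric) diol should give the E-alkene while the dioxolane carbons are untouched.

**Step 2**
Reactants: 2 (4S,4'S)-4,4'-[(E)-ethene-1,2-diyl]bis(2,2-dimethyl-1,3-dioxolane); 3 maleic anhydride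
Product: 4 (1R,5S,6R,7R)-6,7-bis[(4S)-2,2-dimethyl-1,3-dioxolan-4-yl]-3-oxabicyclo[3.2.0]heptane-2,4-dione (cis-fused anhydride, dioxolanyl groups trans; used crude)
Conditions: hν (300 nm), acetone (solvent and triplet sensitiser), 3 (3 equiv), Ar, −20 °C
Reagents that add atoms: none
Why: Acetone triplet sensitises 3, whose electrophilic triplet adds to one alkene carbon of 2 to give a triplet 1,4-biradical that closes after intersystem crossing; this is the sensitised maleic anhydride–alkene [2+2] photocycloaddition known for acyclic trans-1,2-disubstituted alkenes with allylic heteroatoms. The cyclobutane closes by radical recombination within the 1,4-biradical (intermolecular, stepwise [2+2]), and the five-membered anhydride ring carried in from 3 enforces a cis fusion. The two dioxolanyl-bearing ring carbons are controlled by the dioxolane carbons: the first bond should form on the alkene face defined by the inside-alkoxy arrangement (allylic C–O inside, dioxolane CH2 anti to the incoming carbon, hydrogen outside), the sense seen in dihydroxylations and nitrile oxide additions to allylic ethers, and because the two ends of 2 are related by its C2 axis both dioxolanes direct to the same face. Their trans relation is inherited from the E-alkene, the biradical closing through the less hindered rotamer, which leaves one diastereomer possible per face. The two anhydride-derived carbons are set only provisionally (cis) and are equilibrated in step 3. The step needs cross- over homo-addition, secured because only 3 is excited and 2 has no chromophore (the insoluble dimer of 3 is filtered off), and facial selectivity, secured by the allylic stereocentres; the minor facial isomer is a diastereomer and is removed at 7.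

**Step 3**
Reactants: 4 (1R,5S,6R,7R)-6,7-bis[(4S)-2,2-dimethyl-1,3-dioxolan-4-yl]-3-oxabicyclo[3.2.0]heptane-2,4-dione
Product: 7 dimethyl (1S,2S,3R,4R)-3,4-bis[(4S)-2,2-dimethyl-1,3-dioxolan-4-yl]cyclobutane-1,2-dicarboxylate (all-trans), via cis-diacid 5 (not isolated), via cis-diester 6 (not isolated)
Conditions: H2O, pyridine (cat.), THF, 40 °C; TMSCHN2, PhMe/MeOH, 0 °C; concentrate; NaOMe, MeOH, 65 °C; chromatography
Reagents that add atoms: water (O); trimethylsilyldiazomethane (C[Si](C)(C)C=[N+]=[N-])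
Why: Anhydride hydrolysis and diazoalkane esterification are followed by methoxide equilibration, in which the ester-bearing carbon that is cis to both neighbours should epimerise through its enolate to the all-trans (thermodynamic) diester, while the two non-enolisable dioxolanyl-bearing carbons hold the absolute configuration.

**Step 4**
Reactants: 7 dimethyl (1S,2S,3R,4R)-3,4-bis[(4S)-2,2-dimethyl-1,3-dioxolan-4-yl]cyclobutane-1,2-dicarboxylate
Product: 8 {(1R,2R,3S,4S)-3,4-bis[(4S)-2,2-dimethyl-1,3-dioxolan-4-yl]cyclobutane-1,2-diyl}dimethanol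
Conditions: LiAlH4, THF, 0 °C; Fieser work-up
Reagents that add atoms: none
Why: LiAlH4 reduction of both esters to primary alcohols; no stereocentre is touched and the acetonides are inert to hydride.

**Step 5**
Reactants: 8 {(1R,2R,3S,4S)-3,4-bis[(4S)-2,2-dimethyl-1,3-dioxolan-4-yl]cyclobutane-1,2-diyl}dimethanol
Product: 9 (4S,4'S)-4,4'-[(1S,2S,3R,4R)-3,4-bis(azidomethyl)cyclobutane-1,2-diyl]bis(2,2-dimethyl-1,3-dioxolane)
Conditions: PPh3, DIAD, (PhO)2P(O)N3, THF, 0 °C to rt
Reagents that add atoms: diphenylphosphoryl azide (O=P(N=[N+]=[N-])(Oc1ccccc1)Oc1ccccc1)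
Why: Mitsunobu azidation at two unhindered primary carbinols, with no stereocentre involved.

**Step 6**
Reactants: 9 (4S,4'S)-4,4'-[(1S,2S,3R,4R)-3,4-bis(azidomethyl)cyclobutane-1,2-diyl]bis(2,2-dimethyl-1,3-dioxolane); 10 2-(trichloroacetyl)pyrrole
Product: 12 N,N'-({(1R,2R,3S,4S)-3,4-bis[(4S)-2,2-dimethyl-1,3-dioxolan-4-yl]cyclobutane-1,2-diyl}bis(methylene))bis(1H-pyrrole-2-carboxamide), via diamine 11 (not isolated)
Conditions: H2 (1 atm), Pd/C, MeOH, rt; filter; 10 (2.2 equiv), Et3N, MeCN, rt
Reagents that add atoms: 2-(trichloroacetyl)pyrrole as the second equivalent of 10 (O=C(c1ccc[nH]1)C(Cl)(Cl)Cl)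
Why: Catalytic hydrogenation of the azides to the diamine, then haloform-type acyl transfer from the trichloromethyl ketone to each of the two primary amines (one molecule of 10 per amine, two in all), the standard entry to pyrrole-2-carboxamides.

**Step 7**
Reactants: 12 N,N'-({(1R,2R,3S,4S)-3,4-bis[(4S)-2,2-dimethyl-1,3-dioxolan-4-yl]cyclobutane-1,2-diyl}bis(methylene))bis(1H-pyrrole-2-carboxamide)
Product: 13 N,N'-({(1R,2R,3S,4S)-3,4-bis[(1S)-1,2-dihydroxyethyl]cyclobutane-1,2-diyl}bis(methylene))bis(1H-pyrrole-2-carboxamide)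
Conditions: AcOH/H2O (4:1), 45 °C
Reagents that add atoms: none
Why: Acid-catalysed acetonide hydrolysis, which 2-acylpyrroles and secondary amides tolerate.

**Step 8**
Reactants: 13 N,N'-({(1R,2R,3S,4S)-3,4-bis[(1S)-1,2-dihydroxyethyl]cyclobutane-1,2-diyl}bis(methylene))bis(1H-pyrrole-2-carboxamide)
Product: 14 the bis(primary 4-methylbenzenesulfonate) of 13, N,N'-({(1R,2R,3S,4S)-3,4-bis[(1S)-1-hydroxy-2-(tosyloxy)ethyl]cyclobutane-1,2-diyl}bis(methylene))bis(1H-pyrrole-2-carboxamide)
Conditions: TsCl (2.2 equiv), Bu2SnO (5 mol %), Et3N, CH2Cl2/THF, 0 °C to rt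
Reagents that add atoms: 4-methylbenzenesulfonyl chloride (Cc1ccc(cc1)S(Cl)(=O)=O)
Why: Stannylene-acetal-mediated sulfonylation of a terminal 1,2-diol is selective for the primary hydroxyl, and pyrrole and amide NH are not sulfonylated by TsCl/Et3N.

**Step 9**
Reactants: 14 N,N'-({(1R,2R,3S,4S)-3,4-bis[(1S)-1-hydroxy-2-(tosyloxy)ethyl]cyclobutane-1,2-diyl}bis(methylene))bis(1H-pyrrole-2-carboxamide)
Product: 15 N,N'-({(1R,2R,3S,4S)-3,4-bis[(1S)-2-azido-1-hydroxyethyl]cyclobutane-1,2-diyl}bis(methylene))bis(1H-pyrrole-2-carboxamide)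
Conditions: NaN3, DMF, 60 °C
Reagents that add atoms: sodium azide ([Na+].[N-]=[N+]=[N-])
Why: SN2 displacement of the primary tosylates by azide; any epoxide formed through the neighbouring hydroxyl is opened by azide at the same terminal carbon.

**Step 10**
Reactants: 15 N,N'-({(1R,2R,3S,4S)-3,4-bis[(1S)-2-azido-1-hydroxyethyl]cyclobutane-1,2-diyl}bis(methylene))bis(1H-pyrrole-2-carboxamide)
Product: 16 N,N'-{[(1R,2R,3S,4S)-3,4-bis(azidoacetyl)cyclobutane-1,2-diyl]bis(methylene)}bis(1H-pyrrole-2-carboxamide)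
Conditions: Dess–Martin periodinane, MeCN/CH2Cl2, 0 °C to rt
Reagents that add atoms: none
Why: Dess–Martin oxidation of the secondary alcohols to α-azido ketones under non-basic conditions; the two carbinol stereocentres are erased here, and the adjacent ring carbons, now enolisable, already hold the thermodynamically preferred all-trans arrangement.

**Step 11**
Reactants: 16 N,N'-{[(1R,2R,3S,4S)-3,4-bis(azidoacetyl)cyclobutane-1,2-diyl]bis(methylene)}bis(1H-pyrrole-2-carboxamide); 17 cyanamide
Product: 19 N,N'-{[(1R,2R,3S,4S)-3,4-bis(2-amino-1H-imidazol-5-yl)cyclobutane-1,2-diyl]bis(methylene)}bis(1H-pyrrole-2-carboxamide) (target), via bis(aminoketone) dihydrochloride 18 (not isolated)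
Conditions: H2 (1 atm), Pd/C, HCl (2.2 equiv), MeOH/H2O, rt; filter, concentrate; 17 (10 equiv), H2O, pH 4.5, 95 °C; NaOH to pH 10, reversed-phase chromatography
Reagents that add atoms: cyanamide as the second equivalent of 17 (NC#N)
Why: Hydrogenation in the presence of HCl should give the bis(α-amino ketone) as its stable salt, and one molecule of cyanamide then condenses with each of the two α-amino ketones (guanylation of the amine, cyclisation onto the ketone, dehydration; Marckwald-type 2-aminoimidazole synthesis); the pyrroles carry no halogen, so hydrogenation is harmless.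

**Compound list**
1 | 1,2:5,6-di-O-isopropylidene-D-mannitol | CC1(C)OC[C@@H](O1)[C@@H](O)[C@H](O)[C@H]1COC(C)(C)O1 | starting material
2 | (4S,4'S)-4,4'-[(E)-ethene-1,2-diyl]bis(2,2-dimethyl-1,3-dioxolane) | CC1(C)OC[C@@H](O1)/C=C/[C@H]1COC(C)(C)O1 | intermediate
3 | maleic anhydride | O=C1OC(=O)C=C1 | starting material
4 | (1R,5S,6R,7R)-6,7-bis[(4S)-2,2-dimethyl-1,3-dioxolan-4-yl]-3-oxabicyclo[3.2.0]heptane-2,4-dione | CC1(C)OC[C@@H](O1)[C@H]2[C@@H]3C(=O)OC(=O)[C@@H]3[C@@H]2[C@H]4COC(C)(C)O4 | intermediate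
5 | (1R,2S,3R,4R)-3,4-bis[(4S)-2,2-dimethyl-1,3-dioxolan-4-yl]cyclobutane-1,2-dicarboxylic acid (cis-diacid) | CC1(C)OC[C@@H](O1)[C@H]2[C@H](C(=O)O)[C@H](C(=O)O)[C@@H]2[C@H]3COC(C)(C)O3 | intermediate
6 | dimethyl (1R,2S,3R,4R)-3,4-bis[(4S)-2,2-dimethyl-1,3-dioxolan-4-yl]cyclobutane-1,2-dicarboxylate (cis-diester) | CC1(C)OC[C@@H](O1)[C@H]2[C@H](C(=O)OC)[C@H](C(=O)OC)[C@@H]2[C@H]3COC(C)(C)O3 | intermediate
7 | dimethyl (1S,2S,3R,4R)-3,4-bis[(4S)-2,2-dimethyl-1,3-dioxolan-4-yl]cyclobutane-1,2-dicarboxylate (all-trans) | CC1(C)OC[C@@H](O1)[C@H]2[C@H](C(=O)OC)[C@@H](C(=O)OC)[C@@H]2[C@H]3COC(C)(C)O3 | intermediate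
8 | {(1R,2R,3S,4S)-3,4-bis[(4S)-2,2-dimethyl-1,3-dioxolan-4-yl]cyclobutane-1,2-diyl}dimethanol | CC1(C)OC[C@@H](O1)[C@H]2[C@H](CO)[C@@H](CO)[C@@H]2[C@H]3COC(C)(C)O3 | intermediate
9 | (4S,4'S)-4,4'-[(1S,2S,3R,4R)-3,4-bis(azidomethyl)cyclobutane-1,2-diyl]bis(2,2-dimethyl-1,3-dioxolane) | CC1(C)OC[C@@H](O1)[C@H]2[C@H](CN=[N+]=[N-])[C@@H](CN=[N+]=[N-])[C@@H]2[C@H]3COC(C)(C)O3 | intermediate
10 | 2-(trichloroacetyl)pyrrole | O=C(c1ccc[nH]1)C(Cl)(Cl)Cl | starting material
11 | {(1R,2R,3S,4S)-3,4-bis[(4S)-2,2-dimethyl-1,3-dioxolan-4-yl]cyclobutane-1,2-diyl}dimethanamine (diamine) | CC1(C)OC[C@@H](O1)[C@H]2[C@H](CN)[C@@H](CN)[C@@H]2[C@H]3COC(C)(C)O3 | intermediate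
12 | N,N'-({(1R,2R,3S,4S)-3,4-bis[(4S)-2,2-dimethyl-1,3-dioxolan-4-yl]cyclobutane-1,2-diyl}bis(methylene))bis(1H-pyrrole-2-carboxamide) | CC1(C)OC[C@@H](O1)[C@H]2[C@H](CNC(=O)c4ccc[nH]4)[C@@H](CNC(=O)c4ccc[nH]4)[C@@H]2[C@H]3COC(C)(C)O3 | intermediate
13 | N,N'-({(1R,2R,3S,4S)-3,4-bis[(1S)-1,2-dihydroxyethyl]cyclobutane-1,2-diyl}bis(methylene))bis(1H-pyrrole-2-carboxamide) | OC[C@@H](O)[C@H]1[C@H](CNC(=O)c2ccc[nH]2)[C@@H](CNC(=O)c2ccc[nH]2)[C@@H]1[C@H](O)CO | intermediate
14 | N,N'-({(1R,2R,3S,4S)-3,4-bis[(1S)-1-hydroxy-2-(tosyloxy)ethyl]cyclobutane-1,2-diyl}bis(methylene))bis(1H-pyrrole-2-carboxamide) | Cc1ccc(cc1)S(=O)(=O)OC[C@@H](O)[C@H]2[C@H](CNC(=O)c3ccc[nH]3)[C@@H](CNC(=O)c3ccc[nH]3)[C@@H]2[C@H](O)COS(=O)(=O)c1ccc(C)cc1 | intermediate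
15 | N,N'-({(1R,2R,3S,4S)-3,4-bis[(1S)-2-azido-1-hydroxyethyl]cyclobutane-1,2-diyl}bis(methylene))bis(1H-pyrrole-2-carboxamide) | [N-]=[N+]=NC[C@@H](O)[C@H]1[C@H](CNC(=O)c2ccc[nH]2)[C@@H](CNC(=O)c2ccc[nH]2)[C@@H]1[C@H](O)CN=[N+]=[N-] | intermediate
16 | N,N'-{[(1R,2R,3S,4S)-3,4-bis(azidoacetyl)cyclobutane-1,2-diyl]bis(methylene)}bis(1H-pyrrole-2-carboxamide) | [N-]=[N+]=NCC(=O)[C@H]1[C@H](CNC(=O)c2ccc[nH]2)[C@@H](CNC(=O)c2ccc[nH]2)[C@@H]1C(=O)CN=[N+]=[N-] | intermediate
17 | cyanamide | NC#N | starting material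
18 | N,N'-{[(1R,2R,3S,4S)-3,4-bis(aminoacetyl)cyclobutane-1,2-diyl]bis(methylene)}bis(1H-pyrrole-2-carboxamide) dihydrochloride | Cl.Cl.NCC(=O)[C@H]1[C@H](CNC(=O)c2ccc[nH]2)[C@@H](CNC(=O)c2ccc[nH]2)[C@@H]1C(=O)CN | intermediate
19 | N,N'-{[(1R,2R,3S,4S)-3,4-bis(2-amino-1H-imidazol-5-yl)cyclobutane-1,2-diyl]bis(methylene)}bis(1H-pyrrole-2-carboxamide) | Nc1ncc([C@H]2[C@H](CNC(=O)c3ccc[nH]3)[C@@H](CNC(=O)c3ccc[nH]3)[C@@H]2c2cnc(N)[nH]2)[nH]1 | target

**Total step count:** 11. **Longest linear sequence:** 11 steps (from 1).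

**Steps most likely to fail**

Step 2. What may go wrong: hydrogen abstraction from the allylic, oxygen-bearing C–H of the dioxolanes by the triplet species; slow addition to an alkene flanked by two branched carbons; bond rotation in the biradical with loss of the trans relation; weak facial discrimination by acyclic stereocentres. The fallback replaces stereochemical relay by resolution and exchanges the roles of the partners, while still forming the same two ring bonds in one photocycloaddition. It sets out from 3 and comes back at 16. Sensitised irradiation (acetophenone, MeCN) of 3 with commercial (E)-1,4-dichlorobut-2-ene would give the racemic cis-fused anhydride with trans chloromethyl groups F1, whose anhydride carbons are now the future imidazole-bearing carbons. Acidic methanolysis would give the racemic cis-diester F2, and NaOMe/MeOH would equilibrate it to the racemic all-trans bis(chloromethyl) diester F3. NaN3 in DMF would give the bis(azidomethyl) diester F4; hydrogenation over Pd/C would give the bis(aminomethyl) diester F5, acylated at once with two equivalents of 10 to the bis(pyrrole-2-carboxamide) diester F6. F6 would be resolved by preparative chromatography on a chiral stationary phase, and the enantiomer shown carried on. Excess dimethylsulfoxonium methylide would convert both esters into the bis(β-keto sulfoxonium ylide) F7, HCl would turn this into the bis(chloromethyl ketone) F8, and NaN3 would give 16.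

Step 11. What may go wrong: self-condensation of the free α-amino ketone (dihydropyrazine or cyclic imine formation) if the pH drifts, over-reduction of the ketones, and incomplete twofold condensation with cyanamide. The fallback builds the heterocycle from an α-sulfonyloxy ketone and a protected guanidine instead of from an α-amino ketone; it sets out from 14 and comes back at 19. Dess–Martin oxidation of 14 would give the bis(α-tosyloxy ketone) F9. Condensation with two equivalents of N-Boc-guanidine (CC(C)(C)OC(=O)NC(N)=N) in DMF, a Hantzsch-type imidazole synthesis, would give the bis(1-Boc-2-aminoimidazole) F10. TFA followed by basic work-up would give 19.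

Step 8. What may go wrong: sulfonylation of the secondary hydroxyls as well, premature epoxide closure, and poor solubility of the tetraol. The fallback uses regioselective epoxide opening instead of selective sulfonylation; it sets out from 13 and comes back at 15. Mitsunobu cyclodehydration (PPh3, DIAD, THF) of each terminal 1,2-diol, with the primary oxyphosphonium displaced by the secondary hydroxyl and retention at the carbinol carbon, would give the bis-epoxide F11. NaN3/NH4Cl in MeOH/H2O at 65 °C would open each epoxide at the terminal carbon to give 15.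

**Further compounds**
F1 | step 2 | racemic 6,7-trans-bis(chloromethyl)-3-oxabicyclo[3.2.0]heptane-2,4-dione (one enantiomer drawn) | O=C1OC(=O)[C@@H]2[C@H](CCl)[C@@H](CCl)[C@H]12
F2 | step 2 | racemic dimethyl 3,4-trans-bis(chloromethyl)cyclobutane-1,2-cis-dicarboxylate (one enantiomer drawn) | COC(=O)[C@@H]1[C@H](CCl)[C@@H](CCl)[C@@H]1C(=O)OC
F3 | step 2 | racemic all-trans dimethyl 3,4-bis(chloromethyl)cyclobutane-1,2-dicarboxylate (one enantiomer drawn) | COC(=O)[C@H]1[C@H](CCl)[C@@H](CCl)[C@@H]1C(=O)OC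
F4 | step 2 | racemic all-trans dimethyl 3,4-bis(azidomethyl)cyclobutane-1,2-dicarboxylate (one enantiomer drawn) | COC(=O)[C@H]1[C@H](CN=[N+]=[N-])[C@@H](CN=[N+]=[N-])[C@@H]1C(=O)OC
F5 | step 2 | racemic all-trans dimethyl 3,4-bis(aminomethyl)cyclobutane-1,2-dicarboxylate (one enantiomer drawn) | COC(=O)[C@H]1[C@H](CN)[C@@H](CN)[C@@H]1C(=O)OC
F6 | step 2 | dimethyl (1S,2S,3R,4R)-3,4-bis{[(1H-pyrrole-2-carbonyl)amino]methyl}cyclobutane-1,2-dicarboxylate (racemic, then resolved; needed enantiomer drawn) | COC(=O)[C@H]1[C@H](CNC(=O)c2ccc[nH]2)[C@@H](CNC(=O)c2ccc[nH]2)[C@@H]1C(=O)OC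
F7 | step 2 | bis(dimethylsulfoxonium) ylide of the all-trans bis(β-keto) compound from F6 | C[S+](C)(=O)[CH-]C(=O)[C@H]1[C@H](CNC(=O)c2ccc[nH]2)[C@@H](CNC(=O)c2ccc[nH]2)[C@@H]1C(=O)[CH-][S+](C)(C)=O
F8 | step 2 | N,N'-{[(1R,2R,3S,4S)-3,4-bis(chloroacetyl)cyclobutane-1,2-diyl]bis(methylene)}bis(1H-pyrrole-2-carboxamide) | ClCC(=O)[C@H]1[C@H](CNC(=O)c2ccc[nH]2)[C@@H](CNC(=O)c2ccc[nH]2)[C@@H]1C(=O)CCl
F9 | step 11 | N,N'-{[(1R,2R,3S,4S)-3,4-bis(tosyloxyacetyl)cyclobutane-1,2-diyl]bis(methylene)}bis(1H-pyrrole-2-carboxamide) | Cc1ccc(cc1)S(=O)(=O)OCC(=O)[C@H]2[C@H](CNC(=O)c3ccc[nH]3)[C@@H](CNC(=O)c3ccc[nH]3)[C@@H]2C(=O)COS(=O)(=O)c1ccc(C)cc1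
F10 | step 11 | N,N'-{[(1R,2R,3S,4S)-3,4-bis(2-amino-1-(tert-butoxycarbonyl)-1H-imidazol-4-yl)cyclobutane-1,2-diyl]bis(methylene)}bis(1H-pyrrole-2-carboxamide) | CC(C)(C)OC(=O)n1cc(nc1N)[C@H]2[C@H](CNC(=O)c3ccc[nH]3)[C@@H](CNC(=O)c3ccc[nH]3)[C@@H]2c1cn(C(=O)OC(C)(C)C)c(N)n1
F11 | step 8 | N,N'-({(1R,2R,3S,4S)-3,4-bis[(2S)-oxiran-2-yl]cyclobutane-1,2-diyl}bis(methylene))bis(1H-pyrrole-2-carboxamide) | C1O[C@H]1[C@H]2[C@H](CNC(=O)c3ccc[nH]3)[C@@H](CNC(=O)c3ccc[nH]3)[C@@H]2[C@H]1CO1
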